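**Plan**

1. The target is the all-(4β→8) epicatechin tetramer. Retrosynthesis cuts the three C4–C8 interflavan bonds and, inside unit 3, the C2–C3 bond: unit 3 is traced back to a 2-aryl-2,3-dihydrobenzofuran-3-carbaldehyde in which C2 is still bonded to the later C4.
2. Enabling feature: C4 of unit 3 is benzylic to ring A, whose O1, O5 and O7 stabilise a C4 cation, and C2 carries O1 and ring B and is therefore a good migrating carbon; a C3 acyloxycarbenium ion should pull C2 from C4 onto C3.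
3. Forward: phloroglucinol triether → aryl diazoacetate → carbenoid C–H insertion (five-membered ring, C2–C4 bond) → trans aldehyde → 1,2-shift closes ring C (C2–C3) and leaves C4 as an acetate → unit 4, then unit 2, then unit 1 are joined by C4-cation/C8 Friedel–Crafts couplings → deprotection.
4. Stereochemistry: units 1, 2 and 4 come from (−)-epicatechin; C2 of unit 3 comes from the chiral dirhodium catalyst and is kept through the shift, C3 is set in the shift, and every C4 is set by attack trans to the 3-oxygen.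
5. Units are numbered 1 (top, free C8) to 4 (bottom, C4 = CH2); flavan numbering of unit 3 is used for its precursors; DBB = 3,4-bis(benzyloxy)benzyl, Bn = benzyl.

Key step: step 6

Remark: Whichever enantiomer of Rh2(PTTL)4 is found to give the (2S,3R) sense drawn for 8 is used.

**Step 1**
Reactants: 1 phloroglucinol; 2 3,4-bis(benzyloxy)benzyl chloride (3.3 equiv in all)
Product: 3 1,3,5-tris(DBB-oxy)benzene
Conditions: K2CO3, NaI (cat.), DMF, 60 °C
Reagents that add atoms: 3,4-bis(benzyloxy)benzyl chloride (second equivalent) ClCc1ccc(OCc2ccccc2)c(OCc2ccccc2)c1; 3,4-bis(benzyloxy)benzyl chloride (third equivalent) ClCc1ccc(OCc2ccccc2)c(OCc2ccccc2)c1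
Why: Threefold Williamson etherification, one equivalent of 2 per phenol, should give the C3-symmetric triether in which all ring positions and all three benzylic ether groups are equivalent, so that steps 2 and 4 have no regiochemical choice.

**Step 2**
Reactants: 3 1,3,5-tris(DBB-oxy)benzene
Product: 5 methyl 2-oxo-2-[2,4,6-tris(DBB-oxy)phenyl]acetate, via acid chloride 4 (not isolated)
Conditions: (COCl)2, 2,6-lutidine, CH2Cl2, −20 °C to rt; then MeOH, Et3N, 0 °C
Reagents that add atoms: oxalyl chloride ClC(=O)C(Cl)=O; methanol CO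
Why: The phloroglucinol triether core is nucleophilic enough for an uncatalysed Friedel–Crafts acylation by oxalyl chloride, the first acyl group deactivates the ring against a second one, and methanolysis of the acid chloride should give the keto ester.

**Step 3**
Reactants: 5 methyl 2-oxo-2-[2,4,6-tris(DBB-oxy)phenyl]acetate
Product: 7 methyl 2-diazo-2-[2,4,6-tris(DBB-oxy)phenyl]acetate, via tosylhydrazone 6 (not isolated)
Conditions: TsNHNH2, MeOH–THF, 50 °C; then DBU, CH2Cl2, 0 °C to rt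
Reagents that add atoms: p-toluenesulfonyl hydrazide Cc1ccc(cc1)S(=O)(=O)NN
Why: Bamford–Stevens sequence: the activated keto group of the α-keto ester should condense with the hydrazide, and base-induced loss of sulfinate should give the aryl diazoacetate.

**Step 4**
Reactants: 7 methyl 2-diazo-2-[2,4,6-tris(DBB-oxy)phenyl]acetate
Product: 8 methyl (2S,3R)-2-[3,4-bis(benzyloxy)phenyl]-4,6-bis(DBB-oxy)-2,3-dihydrobenzofuran-3-carboxylate (2,3-cis)
Conditions: Rh2(PTTL)4 [dirhodium tetrakis(N-phthaloyl-tert-leucinate)] (1 mol %, the antipode that gives (2S,3R)-8), toluene, −60 °C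
Reagents that add atoms: none
Why: Intramolecular dirhodium-carbenoid 1,5 C–H insertion into the benzylic C–H of an ortho ether (both ortho ethers are identical) is a known route to cis-2-aryl-2,3-dihydrobenzofuran-3-carboxylates, and the chiral carboxylate ligands should set the configuration of the aryl-bearing carbon (the later C2).

**Step 5**
Reactants: 8 the cis ester
Product: 10 (2S,3S)-2-[3,4-bis(benzyloxy)phenyl]-4,6-bis(DBB-oxy)-2,3-dihydrobenzofuran-3-carbaldehyde (2,3-trans), via cis-aldehyde 9 (not isolated)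
Conditions: i-Bu2AlH (1.1 equiv), CH2Cl2, −78 °C; aq. potassium sodium tartrate; then DBU (0.2 equiv), CH2Cl2, rt
Reagents that add atoms: none
Why: Half-reduction of the ester through the aluminium hemiacetal should give the aldehyde, and DBU should epimerise the enolisable formyl-bearing carbon to the more stable 2,3-trans isomer while the aryl-bearing stereocentre is untouched.

**Step 6**
Reactants: 10 the trans aldehyde
Product: 12 (2R)-2,3-cis-3,4-trans-3,4-diacetoxy-3',4'-bis(benzyloxy)-5,7-bis(DBB-oxy)flavan, via acylal 11 (not isolated)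
Conditions: Ac2O (1.2 equiv), TMSOTf (0.2 equiv), 2,6-di-tert-butyl-4-methylpyridine (0.3 equiv), CH2Cl2 (0.01 M), −78 to −30 °C
Reagents that add atoms: acetic anhydride CC(=O)OC(C)=O
Why: Proposed new method: Ac2O and TMSOTf should turn the aldehyde into acylal 11 and ionise it to the C3 acetoxycarbenium ion, to which the ring bond C2–C4, held parallel to the empty p orbital, shifts suprafacially so that C2 leaves C4 and bonds to C3; the closest known reaction types are the semipinacol-type 1,2-alkyl shift that opens the acid-catalysed aldehyde–ketone rearrangement and the ring enlargement of cycloalkanecarbaldehydes, here interrupted because the cation left behind is the flavan-4-yl cation stabilised by O1, O5 and O7 of ring A. Ring C (six-membered) is closed by this 1,2-carbon shift, a one-carbon enlargement of the five-membered ring and not an end-to-end cyclisation, and the cation is held by the neighbouring 3-acetoxy group as a cis-fused acetoxonium ion that acetate opens at C4. C2 migrates with retention and so keeps the configuration set in step 4; C3 is set in the shift by the rotamer that turns the O-acetyl oxocarbenium group away from ring A and its C5 ether, which for the 2,3-trans aldehyde places the new C3–O bond cis to the aryl group on C2; C4 is set trans by the acetoxonium opening and is re-formed in step 8 in any case. The step needs migration of C2 in preference to hydride migration, aryl migration and enolisation: C2 carries the O1 lone pair and the electron-rich ring B and should be the best migrating group, aryl migration would leave an unstabilised secondary cation, the hindered pyridine keeps the medium aprotic, and the trans arrangement keeps ring B away from the C3 cation.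

**Step 7**
Reactants: 13 (−)-epicatechin
Product: 14 5,7,3',4'-tetra-O-benzyl-(−)-epicatechin
Conditions: BnBr (4.4 equiv), K2CO3, DMF, 0 °C to rt
Reagents that add atoms: benzyl bromide BrCc1ccccc1
Why: Williamson benzylation should protect the four phenols and leave the much less acidic secondary 3-OH free, with no effect on C2 and C3.

**Step 8**
Reactants: 12 the 3,4-diacetate; 14 tetra-O-benzylepicatechin (3 equiv, excess recovered)
Product: 15 [3-O-acetyl-3',4'-di-O-benzyl-5,7-di-O-DBB-epicatechin]-(4β→8)-[5,7,3',4'-tetra-O-benzylepicatechin]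
Conditions: TMSOTf (0.2 equiv), CH2Cl2, −78 to −40 °C
Reagents that add atoms: none
Why: Lewis-acid ionisation of the 4-acetoxy group gives the flavan-4-yl cation (as its acetoxonium ion), and Friedel–Crafts attack by the nucleophilic C8 of 14 from the face trans to the participating 3-acetoxy group should set the 4β (3,4-trans) interflavan bond, as in known couplings of 3-O-acyl 4-O-activated flavans.

**Step 9**
Reactants: 14 tetra-O-benzylepicatechin
Product: 16 5,7,3',4'-tetra-O-benzyl-4β-(2-ethoxyethoxy)epicatechin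
Conditions: DDQ, 2-ethoxyethanol, CH2Cl2, rt
Reagents that add atoms: 2-ethoxyethanol CCOCCO
Why: DDQ abstracts hydride from the benzylic C4 of the electron-rich flavan, and the alcohol should capture the cation trans to the 3-OH (known oxidative C4 functionalisation).

**Step 10**
Reactants: 15 the dimer (2 equiv, excess recovered); 16 the 4β-(2-ethoxyethoxy) electrophile
Product: 17 [tetra-O-benzylepicatechin]-(4β→8)-[3-O-acetyl-di-O-benzyl-di-O-DBB-epicatechin]-(4β→8)-[tetra-O-benzylepicatechin]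
Conditions: TMSOTf (0.1 equiv), CH2Cl2, −78 °C
Reagents that add atoms: none
Why: The C4 cation from 16 should attack C8 of the upper unit of the nucleophile trans to its own 3-OH, the known regio- and stereochemical course of Lewis-acid chain extension of benzylated procyanidins.

**Step 11**
Reactants: 17 the trimer (2 equiv, excess recovered); 16 the 4β-(2-ethoxyethoxy) electrophile
Product: 18 protected tetramer with the 3-O-acetyl group on unit 3
Conditions: TMSOTf (0.1 equiv), CH2Cl2, −78 °C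
Reagents that add atoms: none
Why: The same Friedel–Crafts chain extension at C8 of the new top unit should give the 4β→8 linked tetramer.

**Step 12**
Reactants: 18 the acetylated tetramer
Product: 19 protected tetramer with all four 3-OH groups free
Conditions: NaOMe (cat.), MeOH–THF, rt
Reagents that add atoms: none
Why: Zemplén transesterification should remove the single secondary acetate without touching the ethers or any stereocentre (all phenols are blocked, so C2 cannot epimerise through a quinone methide).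

**Step 13**
Reactants: 19 the deacetylated tetramer
Product: 20 the target tetramer epicatechin-(4β→8)-epicatechin-(4β→8)-epicatechin-(4β→8)-epicatechin
Conditions: H2 (1 atm), Pd(OH)2/C, THF–MeOH–H2O, rt
Reagents that add atoms: none
Why: Hydrogenolysis should cleave all benzyl and DBB ethers (the DBB groups leave as 4-methylcatechol), while the cyclic secondary benzylic ethers O1–C2 are known to survive these conditions.

**Compound list**

1 | phloroglucinol | Oc1cc(O)cc(O)c1 | starting material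
2 | 3,4-bis(benzyloxy)benzyl chloride | ClCc1ccc(OCc2ccccc2)c(OCc2ccccc2)c1 | starting material
3 | 1,3,5-tris(DBB-oxy)benzene | c1c(OCc2ccc(OCc3ccccc3)c(OCc3ccccc3)c2)cc(OCc2ccc(OCc3ccccc3)c(OCc3ccccc3)c2)cc1OCc1ccc(OCc2ccccc2)c(OCc2ccccc2)c1 | intermediate
4 | 2-oxo-2-[2,4,6-tris(DBB-oxy)phenyl]acetyl chloride | ClC(=O)C(=O)c1c(OCc2ccc(OCc3ccccc3)c(OCc3ccccc3)c2)cc(OCc2ccc(OCc3ccccc3)c(OCc3ccccc3)c2)cc1OCc1ccc(OCc2ccccc2)c(OCc2ccccc2)c1 | intermediate
5 | methyl 2-oxo-2-[2,4,6-tris(DBB-oxy)phenyl]acetate | COC(=O)C(=O)c1c(OCc2ccc(OCc3ccccc3)c(OCc3ccccc3)c2)cc(OCc2ccc(OCc3ccccc3)c(OCc3ccccc3)c2)cc1OCc1ccc(OCc2ccccc2)c(OCc2ccccc2)c1 | intermediate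
6 | tosylhydrazone of 5 | COC(=O)C(=NNS(=O)(=O)c1ccc(C)cc1)c1c(OCc2ccc(OCc3ccccc3)c(OCc3ccccc3)c2)cc(OCc2ccc(OCc3ccccc3)c(OCc3ccccc3)c2)cc1OCc1ccc(OCc2ccccc2)c(OCc2ccccc2)c1 | intermediate
7 | methyl 2-diazo-2-[2,4,6-tris(DBB-oxy)phenyl]acetate | COC(=O)C(=[N+]=[N-])c1c(OCc2ccc(OCc3ccccc3)c(OCc3ccccc3)c2)cc(OCc2ccc(OCc3ccccc3)c(OCc3ccccc3)c2)cc1OCc1ccc(OCc2ccccc2)c(OCc2ccccc2)c1 | intermediate
8 | methyl (2S,3R)-2-[3,4-bis(benzyloxy)phenyl]-4,6-bis(DBB-oxy)-2,3-dihydrobenzofuran-3-carboxylate (cis) | c1c(OCc3ccc(OCc4ccccc4)c(OCc4ccccc4)c3)cc(OCc3ccc(OCc4ccccc4)c(OCc4ccccc4)c3)c2c1O[C@H](c1ccc(OCc3ccccc3)c(OCc3ccccc3)c1)[C@@H]2C(=O)OC | intermediate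
9 | (2S,3R)-2-[3,4-bis(benzyloxy)phenyl]-4,6-bis(DBB-oxy)-2,3-dihydrobenzofuran-3-carbaldehyde (cis) | c1c(OCc3ccc(OCc4ccccc4)c(OCc4ccccc4)c3)cc(OCc3ccc(OCc4ccccc4)c(OCc4ccccc4)c3)c2c1O[C@H](c1ccc(OCc3ccccc3)c(OCc3ccccc3)c1)[C@@H]2C=O | intermediate
10 | (2S,3S)-2-[3,4-bis(benzyloxy)phenyl]-4,6-bis(DBB-oxy)-2,3-dihydrobenzofuran-3-carbaldehyde (trans) | c1c(OCc3ccc(OCc4ccccc4)c(OCc4ccccc4)c3)cc(OCc3ccc(OCc4ccccc4)c(OCc4ccccc4)c3)c2c1O[C@H](c1ccc(OCc3ccccc3)c(OCc3ccccc3)c1)[C@H]2C=O | intermediate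
11 | geminal diacetate (acylal) of 10 | c1c(OCc3ccc(OCc4ccccc4)c(OCc4ccccc4)c3)cc(OCc3ccc(OCc4ccccc4)c(OCc4ccccc4)c3)c2c1O[C@H](c1ccc(OCc3ccccc3)c(OCc3ccccc3)c1)[C@H]2C(OC(C)=O)OC(C)=O | intermediate
12 | (2R)-2,3-cis-3,4-trans-3,4-diacetoxy-3',4'-bis(benzyloxy)-5,7-bis(DBB-oxy)flavan | c1c(OCc3ccc(OCc4ccccc4)c(OCc4ccccc4)c3)cc(OCc3ccc(OCc4ccccc4)c(OCc4ccccc4)c3)c2c1O[C@H](c1ccc(OCc3ccccc3)c(OCc3ccccc3)c1)[C@H](OC(C)=O)[C@H]2OC(C)=O | intermediate
13 | (−)-epicatechin | Oc1cc(O)c2c(c1)O[C@H](c1ccc(O)c(O)c1)[C@H](O)C2 | starting material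
14 | 5,7,3',4'-tetra-O-benzyl-(−)-epicatechin | c1c(OCc3ccccc3)cc(OCc3ccccc3)c2c1O[C@H](c1ccc(OCc3ccccc3)c(OCc3ccccc3)c1)[C@H](O)C2 | intermediate
15 | protected dimer (unit 3 as 3-O-acetate with DBB ethers at O5 and O7, 4β→8 to unit 4) | c1c(OCc3ccc(OCc4ccccc4)c(OCc4ccccc4)c3)cc(OCc3ccc(OCc4ccccc4)c(OCc4ccccc4)c3)c2c1O[C@H](c1ccc(OCc3ccccc3)c(OCc3ccccc3)c1)[C@H](OC(C)=O)[C@H]2c1c(OCc3ccccc3)cc(OCc3ccccc3)c2c1O[C@H](c1ccc(OCc3ccccc3)c(OCc3ccccc3)c1)[C@H](O)C2 | intermediate
16 | 5,7,3',4'-tetra-O-benzyl-4β-(2-ethoxyethoxy)epicatechin | c1c(OCc3ccccc3)cc(OCc3ccccc3)c2c1O[C@H](c1ccc(OCc3ccccc3)c(OCc3ccccc3)c1)[C@H](O)[C@H]2OCCOCC | intermediate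
17 | protected trimer (units 2–3–4, all 4β→8) | c1c(OCc3ccccc3)cc(OCc3ccccc3)c2c1O[C@H](c1ccc(OCc3ccccc3)c(OCc3ccccc3)c1)[C@H](O)[C@H]2c1c(OCc3ccc(OCc4ccccc4)c(OCc4ccccc4)c3)cc(OCc3ccc(OCc4ccccc4)c(OCc4ccccc4)c3)c2c1O[C@H](c1ccc(OCc3ccccc3)c(OCc3ccccc3)c1)[C@H](OC(C)=O)[C@H]2c1c(OCc3ccccc3)cc(OCc3ccccc3)c2c1O[C@H](c1ccc(OCc3ccccc3)c(OCc3ccccc3)c1)[C@H](O)C2 | intermediate
18 | protected tetramer with 3-O-acetyl on unit 3 | c1c(OCc3ccccc3)cc(OCc3ccccc3)c2c1O[C@H](c1ccc(OCc3ccccc3)c(OCc3ccccc3)c1)[C@H](O)[C@H]2c1c(OCc3ccccc3)cc(OCc3ccccc3)c2c1O[C@H](c1ccc(OCc3ccccc3)c(OCc3ccccc3)c1)[C@H](O)[C@H]2c1c(OCc3ccc(OCc4ccccc4)c(OCc4ccccc4)c3)cc(OCc3ccc(OCc4ccccc4)c(OCc4ccccc4)c3)c2c1O[C@H](c1ccc(OCc3ccccc3)c(OCc3ccccc3)c1)[C@H](OC(C)=O)[C@H]2c1c(OCc3ccccc3)cc(OCc3ccccc3)c2c1O[C@H](c1ccc(OCc3ccccc3)c(OCc3ccccc3)c1)[C@H](O)C2 | intermediate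
19 | protected tetramer with four free 3-OH groups | c1c(OCc3ccccc3)cc(OCc3ccccc3)c2c1O[C@H](c1ccc(OCc3ccccc3)c(OCc3ccccc3)c1)[C@H](O)[C@H]2c1c(OCc3ccccc3)cc(OCc3ccccc3)c2c1O[C@H](c1ccc(OCc3ccccc3)c(OCc3ccccc3)c1)[C@H](O)[C@H]2c1c(OCc3ccc(OCc4ccccc4)c(OCc4ccccc4)c3)cc(OCc3ccc(OCc4ccccc4)c(OCc4ccccc4)c3)c2c1O[C@H](c1ccc(OCc3ccccc3)c(OCc3ccccc3)c1)[C@H](O)[C@H]2c1c(OCc3ccccc3)cc(OCc3ccccc3)c2c1O[C@H](c1ccc(OCc3ccccc3)c(OCc3ccccc3)c1)[C@H](O)C2 | intermediate
20 | epicatechin-(4β→8)-epicatechin-(4β→8)-epicatechin-(4β→8)-epicatechin | Oc1cc(O)c2c(c1)O[C@H](c1ccc(O)c(O)c1)[C@H](O)[C@H]2c1c(O)cc(O)c2c1O[C@H](c1ccc(O)c(O)c1)[C@H](O)[C@H]2c1c(O)cc(O)c2c1O[C@H](c1ccc(O)c(O)c1)[C@H](O)[C@H]2c1c(O)cc(O)c2c1O[C@H](c1ccc(O)c(O)c1)[C@H](O)C2 | target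

**Step count**

Total: 13 steps. Longest linear sequence: 11 steps (1–6, 8, 10–13).

**Steps most likely to fail**

Step 6. The C3 cation may instead take a hydride from C4, after which the five-membered ring aromatises to a benzofuran. C2 may also lose its configuration through reversible heterolysis of the C2–C4 bond, or the shift may run through the other rotamer and give the 2,3-trans series. The fallback uses only known chemistry and takes unit 3 from the chiral pool as well. It sets out from 14 and 16: coupling with TMSOTf (cat.) in CH2Cl2 at −78 °C, with 14 in excess, gives the perbenzylated epicatechin-(4β→8)-epicatechin F1. Two further chain extensions with 16 under the same conditions give the perbenzylated trimer F2 and the perbenzylated tetramer F3. Hydrogenolysis of F3 (H2, Pd(OH)2/C) returns to the route at 20.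

Step 8. Under the hard Lewis acid the DBB ethers of ring A may ionise, and the C4 cation may add to a second molecule of 12 instead of to 14 (self-condensation). The fallback changes the leaving group and the mode of activation. It sets out from 12: benzyl mercaptan and BF3·OEt2 in CH2Cl2 at −40 °C give the 4β-benzylthio 3-O-acetate F4. F4 is then activated thiophilically with AgBF4 in THF–CH2Cl2 at 0 °C in the presence of 14, conditions under which ethers and acetates are inert, and the route is rejoined at 15.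

Step 3. Condensation with the hydrazide may stall at a keto group shielded by two ortho ethers, and forcing it with acid and heat may cleave the benzylic ethers. The fallback avoids the keto ester altogether. It sets out from 3: N-iodosuccinimide in MeCN at 0 °C gives the aryl iodide F5. Coupling of F5 with methyl diazoacetate (Pd(PPh3)4, Ag2CO3, Et3N, toluene, rt), which keeps the diazo group, rejoins the route at 7.

**Further compounds**

F1 | step 6 | octa-O-benzyl epicatechin-(4β→8)-epicatechin | c1c(OCc3ccccc3)cc(OCc3ccccc3)c2c1O[C@H](c1ccc(OCc3ccccc3)c(OCc3ccccc3)c1)[C@H](O)[C@H]2c1c(OCc3ccccc3)cc(OCc3ccccc3)c2c1O[C@H](c1ccc(OCc3ccccc3)c(OCc3ccccc3)c1)[C@H](O)C2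
F2 | step 6 | dodeca-O-benzyl epicatechin-(4β→8)-epicatechin-(4β→8)-epicatechin | c1c(OCc3ccccc3)cc(OCc3ccccc3)c2c1O[C@H](c1ccc(OCc3ccccc3)c(OCc3ccccc3)c1)[C@H](O)[C@H]2c1c(OCc3ccccc3)cc(OCc3ccccc3)c2c1O[C@H](c1ccc(OCc3ccccc3)c(OCc3ccccc3)c1)[C@H](O)[C@H]2c1c(OCc3ccccc3)cc(OCc3ccccc3)c2c1O[C@H](c1ccc(OCc3ccccc3)c(OCc3ccccc3)c1)[C@H](O)C2
F3 | step 6 | hexadeca-O-benzyl epicatechin-(4β→8)-epicatechin-(4β→8)-epicatechin-(4β→8)-epicatechin | c1c(OCc3ccccc3)cc(OCc3ccccc3)c2c1O[C@H](c1ccc(OCc3ccccc3)c(OCc3ccccc3)c1)[C@H](O)[C@H]2c1c(OCc3ccccc3)cc(OCc3ccccc3)c2c1O[C@H](c1ccc(OCc3ccccc3)c(OCc3ccccc3)c1)[C@H](O)[C@H]2c1c(OCc3ccccc3)cc(OCc3ccccc3)c2c1O[C@H](c1ccc(OCc3ccccc3)c(OCc3ccccc3)c1)[C@H](O)[C@H]2c1c(OCc3ccccc3)cc(OCc3ccccc3)c2c1O[C@H](c1ccc(OCc3ccccc3)c(OCc3ccccc3)c1)[C@H](O)C2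
F4 | step 8 | (2R)-2,3-cis-3,4-trans-3-acetoxy-4-(benzylthio)-3',4'-bis(benzyloxy)-5,7-bis(DBB-oxy)flavan | c1c(OCc3ccc(OCc4ccccc4)c(OCc4ccccc4)c3)cc(OCc3ccc(OCc4ccccc4)c(OCc4ccccc4)c3)c2c1O[C@H](c1ccc(OCc3ccccc3)c(OCc3ccccc3)c1)[C@H](OC(C)=O)[C@H]2SCc3ccccc3
F5 | step 3 | 2-iodo-1,3,5-tris(DBB-oxy)benzene | Ic1c(OCc2ccc(OCc3ccccc3)c(OCc3ccccc3)c2)cc(OCc2ccc(OCc3ccccc3)c(OCc3ccccc3)c2)cc1OCc1ccc(OCc2ccccc2)c(OCc2ccccc2)c1
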